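## Structural features

The target, (1S,3S)-1-[(12Z)-16-phenylhexadec-12-en-1-yl]cyclohex-4-ene-1,3-diol, has one carbocycle. It is numbered here C1 (secondary allylic carbinol), C2=C3 (ring alkene), C4 (CH2), C5 (tertiary carbinol) and C6 (the CH2 between the two carbinol carbons). An unbranched chain C1'–C16' sits on C5, carries a Z-alkene at C12'=C13' and ends in a phenyl ring on C16'. The stereocentres C1 and C5 stand 1,3 to each other across C6 and hold their hydroxyl groups on the same ring face. Both alcohols are easily ionised or dehydrated by acid (loss of both would aromatise the ring), and the chain Z-alkene is open to electrophilic oxidants, hydrogenation and geometric isomerisation by acids, radicals or metal hydrides. The real difficulty is the absolute configuration of C5: its three carbon substituents C4, C6 and C1' are all CH2 groups that differ only further out, so no reagent adding to a C5 carbonyl could tell them apart. A second difficulty is to place the ring alkene at C2=C3 and not toward C6, and to tie C1 to C5. The key step uses the fact that the C5 oxygen is β to C1: with C1 as a ketone and C5=C6 as the enone alkene, C5 is trigonal, and its oxygen can be delivered to one face together with the C6–O bond as an oxirane. That oxirane afterwards blocks C6, steers the reduction at C1 and is finally opened at C6.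

## Logic of the disconnections

**15 ⇒ 14.** The C6–H bond is cut and the C6–O bond restored, so that the C5 oxygen and C6 form an oxirane cis to the C1 hydroxyl. A cis-1,3-diol with a CH2 between the carbinols is the hydride-opening product of a cis-2,3-epoxy alcohol, and the C5–O bond is never broken. The gain is a rigid bicycle in which both carbinol configurations follow from one facial choice. The forward step must put hydride on the secondary C6 and not on the fully substituted C5, and must leave both alkenes and the allylic C1–O bond alone.

**14 ⇒ 13.** The C1–H bond is cut, turning C1 into a ketone conjugated with C2=C3. The neighbouring oxirane differentiates the two faces of this carbonyl, so C1 needs no independent control. One stereocentre disappears and C1 regains the carbonyl on which all earlier steps depend. The forward step must be a 1,2-reduction from the face opposite the oxirane oxygen, and mild, because 13 can aromatise by base-induced opening of the oxirane.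

**13 ⇒ 12 ⇒ 11.** The C2=C3 π bond is removed by way of the C1 silyl enol ether 12. The alkene is α,β to the C1 carbonyl and can therefore come from dehydrogenation. The regiochemistry is unambiguous because enolisation toward the oxirane carbon C6 is not available. What remains is the saturated 11, the direct product of an enone epoxidation. The forward steps need an enol silylation that does not open the oxirane and a dehydrogenation that tolerates C12'=C13'.

**11 ⇒ 10 (key).** The C5–O and C6–O bonds are cut together, which removes the oxirane ring and both stereocentres. This is the only point where C5 can be made from a trigonal carbon, so the three CH2 neighbours of C5 never have to be distinguished. The gain is an achiral precursor with every carbon atom in place. The demand is enantiofacial control on a β,β-disubstituted enone and an oxidant that ignores the chain alkene.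

**10 ⇒ 6 + 7.** The C5–C1' bond is cut. A 3-alkylcyclohex-2-enone is what results when a carbon nucleophile adds to the carbonyl of a vinylogous ester and acid then transposes the carbonyl. Ring and chain separate at their only junction, which gives a convergent assembly from the commercial ring 7 and the linear bromide 6. The forward step needs clean formation of the organomagnesium 8, 1,2-addition to give 9, and a hydrolysis mild enough for the Z-alkene.

**6 ⇒ 2 + 4.** The C12'=C13' double bond is cut. A 1,2-dialkyl Z-alkene is the normal outcome of an unstabilised ylide (5) with an aldehyde, and the cut leaves two commercial ω-functionalised chains. The forward step must be Z-selective (lithium-free base, low temperature), and 5 must attack the aldehyde and not the C–Br terminus.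

**2 ⇒ 1 and 4 ⇒ 3.** The C–P bond of 2 and the aldehyde oxidation level of 4 are traced back to the commercial bromide 1 and bromo alcohol 3. The only demand is that the oxidation of 3 stops at the aldehyde and spares the C–Br bond.

## Other disconnections considered

**Alternative 1:** carbonate-tethered iodocyclisation.
- **Cut:** the C1–O bond; the C2=C3 alkene arises afterwards by loss of HI.
- **Forward key step:** IBr would activate the C1=C2 alkene of tert-butyl (1S)-1-[12-(tert-butyldimethylsilyloxy)dodecyl]cyclohex-3-en-1-yl carbonate A1. The carbonate carbonyl oxygen would close onto C1 anti to iodine, with loss of the tert-butyl group, to give (1S,5S,6S)-6-iodo-1-[12-(tert-butyldimethylsilyloxy)dodecyl]-2,4-dioxabicyclo[3.3.1]nonan-3-one A2.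
- **Locant:** with the chain-bearing bridgehead as position 1, the iodinated carbon neighbours the C–H bridgehead and takes locant 6. A locant of 8 would wrongly put iodine next to the quaternary carbon.
- **In favour:** a carbonate can bridge C1 and C5 only on one face, so the cis relationship is enforced by ring geometry. On relative configuration this is the equal of the chosen plan and arguably better than a reagent-dependent carbonyl reduction. The iodine in A2 lies anti to a C3 hydrogen and not to the C1 hydrogen, so elimination should give C2=C3 cleanly. No sensitive epoxy enone is involved.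
- **Against:** the cyclisation only relays configuration from C5. A1 must already be one enantiomer, and its stereocentre differs only in a CH2–CH= arm versus a CH2–CH2 arm, so a resolution would be needed. IBr is an electrophile and would also attack C12'=C13'. The chain therefore has to be carried as a silyl ether stub and completed afterwards (desilylation, oxidation, Z-olefination) on a molecule holding a base-labile carbonate.
- **Comparison:** structurally it solves the 1,3-relationship elegantly but leaves the hard centre C5 unsolved. Mechanistically its electrophilic activation clashes with the chain alkene, whereas the nucleophilic oxidant of the chosen plan is orthogonal to it. In step economy it would need about a dozen operations including a resolution, against nine.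

**Alternative 2:** Ireland–Claisen ring contraction.
- **Cut:** the C4–C5 bond.
- **Forward key step:** the silyl ketene acetal of (5S,6S)-5-(tert-butyldimethylsilyloxy)-6-ethenyl-3-[(4-methoxybenzyl)oxy]oxan-2-one A3 (either C3 epimer) would rearrange by a [3,3] shift through a boat-like transition state. This would give (1S,5S)-5-(tert-butyldimethylsilyloxy)-1-[(4-methoxybenzyl)oxy]cyclohex-3-ene-1-carboxylic acid A4.
- **In favour:** the ring, the C2=C3 alkene and the C5 configuration would all appear in one concerted, suprafacial step. C5 is set by chirality transfer from a secondary allylic C–O stereocentre that is easy to make. The alkene position is fixed by the mechanism. On predictability of the stereochemical sense and on alkene placement this is the better of the two plans.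
- **Against:** A3 needs two adjacent stereocentres in a cis relationship plus a protected α-hydroxy group, which is a multi-step preparation. A4 carries a carboxyl group where the target has a sixteen-carbon chain. The carboxyl carbon becomes C1', a neopentyl-type position next to a fully substituted carbon. Attaching the other fifteen carbons means reduction, re-oxidation and olefination, then saturation of a new C1'=C2' alkene beside the ring alkene and C12'=C13', for which no selective handle exists. Two protecting groups must also be removed.
- **Comparison:** structurally it is stronger at the ring and much weaker at the C5–C1' junction, which the chosen plan makes in one Grignard step. Mechanistically a pericyclic transfer is more certain than a catalyst-controlled face selection. In step economy it would be clearly longer, probably beyond fifteen steps.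

**Alternative 3:** glycidyl tosylate linchpin, then ring-closing metathesis.
- **Cut:** the C3–C4 and C1–C6 bonds in the key step; C1–C2 and C2=C3 are made later.
- **Forward key step:** [(2S)-2-[(12Z)-16-phenylhexadec-12-en-1-yl]oxiran-2-yl]methyl 4-methylbenzenesulfonate A5 would be opened at its oxirane CH2 by vinylmagnesium bromide with CuI. The alkoxide would displace the tosylate to form the transposed oxirane, and 2-lithio-1,3-dithiane would open that in the same flask. The product would be (4S,16Z)-4-[(1,3-dithian-2-yl)methyl]-20-phenylicosa-1,16-dien-4-ol A6.
- **In favour:** the C5 configuration would come from a titanium–tartrate epoxidation preceding A5. Like the chosen key step, that starts from a trigonal C5 and never has to tell three CH2 groups apart, so on the central problem this alternative is the equal of the chosen plan. Cuprate and dithiane anions ignore the chain alkene, and the coupling is convergent.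
- **Against:** no ring closes and C1 is not set. After A6 the dithiane must be unmasked beside two alkenes, giving a carbonyl group β to a tertiary alcohol that is prone to retro-aldol cleavage and dehydration. The vinyl addition would have only weak 1,3-induction from C5. The ring closure with a second-generation Grubbs catalyst would take place in the presence of C12'=C13', which the ruthenium alkylidene and the released ethylene can scramble or cleave.
- **Comparison:** structurally it is equal on C5 and weaker on C1 and on the ring. Mechanistically the metathesis threatens the one fragile group that the chosen plan never exposes to a reactive metal alkylidene. In step economy it would be comparable to slightly longer, at roughly eleven to thirteen steps.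

Key step: step 5

Assumption: the 9-amino-9-deoxy-epi-quinine salt is taken to deliver the peroxide to the face of C5 that leads to the (1S,6S) oxide 11; if its intrinsic sense is the opposite, the pseudoenantiomeric 9-amino-9-deoxy-epi-quinidine salt is used in step 5 and nothing else changes.

## Route

Step 1
Reactants: 1 (4-bromobutyl)benzene
Product: 2 (4-phenylbutyl)triphenylphosphonium bromide
Conditions: PPh3, MeCN, reflux
Reagents that add atoms: triphenylphosphine, c1ccc(cc1)P(c1ccccc1)c1ccccc1
Why: SN2 quaternisation of an unhindered primary bromide by the phosphine; the salt should crystallise and is dried before use in the Wittig reaction.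

Step 2
Reactants: 3 12-bromododecan-1-ol
Product: 4 12-bromododecanal
Conditions: TEMPO (cat.), PhI(OAc)2, CH2Cl2, rt
Reagents that add atoms: none
Why: Oxoammonium (TEMPO) catalysed oxidation of a primary alcohol, which stops at the aldehyde and leaves the primary bromide untouched; it avoids chromium reagents, cryogenic conditions and malodorous by-products.

Step 3
Reactants: 2 (4-phenylbutyl)triphenylphosphonium bromide; 4 12-bromododecanal
Product: 6 [(4Z)-16-bromohexadec-4-en-1-yl]benzene, via phosphorus ylide 5 (not isolated)
Conditions: NaN(SiMe3)2, THF, 0 °C; then 4, −78 °C to rt
Reagents that add atoms: none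
Why: Wittig olefination with an unstabilised ylide under lithium-free conditions, where kinetic formation of the cis-oxaphosphetane should give the Z-alkene; at −78 °C the ylide should add to the aldehyde much faster than it alkylates the primary bromide.

Step 4
Reactants: 6 [(4Z)-16-bromohexadec-4-en-1-yl]benzene; 7 3-ethoxycyclohex-2-en-1-one
Product: 10 3-[(12Z)-16-phenylhexadec-12-en-1-yl]cyclohex-2-en-1-one, via Grignard reagent 8 (not isolated), via magnesium alkoxide adduct 9 (not isolated)
Conditions: Mg, I2 (cat.), THF, 40 °C; then 7, THF, 0 °C to rt; then 1 M aq. HCl, rt
Reagents that add atoms: water, O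
Why: Stork–Danheiser sequence: the Grignard reagent adds 1,2 to the vinylogous ester, and dilute acid then hydrolyses the enol ether and eliminates the tertiary hydroxyl to give the transposed 3-alkyl enone; the remote Z-alkene is inert to magnesium and to brief contact with dilute acid.

Step 5
Reactants: 10 3-[(12Z)-16-phenylhexadec-12-en-1-yl]cyclohex-2-en-1-one
Product: 11 (1S,6S)-6-[(12Z)-16-phenylhexadec-12-en-1-yl]-7-oxabicyclo[4.1.0]heptan-2-one
Conditions: 9-amino-9-deoxy-epi-quinine bis(trifluoroacetate) (10 mol%), aq. H2O2 (1.5 equiv), 1,4-dioxane, 30–50 °C
Reagents that add atoms: hydrogen peroxide, OO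
Why: The primary amine of the catalyst condenses with the C1 carbonyl to a transient iminium ion, hydrogen peroxide adds as a nucleophile to C5, and the resulting β-hydroperoxy enamine attacks the proximal peroxide oxygen through C6 with loss of water, after which hydrolysis releases 11 and the amine. The closest known reaction type is the primary-amine-salt-catalysed asymmetric Weitz–Scheffer epoxidation of cyclic enones with aqueous hydrogen peroxide, which is established for 3-alkylcyclohex-2-enones. The oxirane closes in a 3-exo-tet mode at oxygen. The C5 stereocentre is set in the conjugate addition under catalyst control: the protonated quinuclidine is thought to hold the peroxide by hydrogen bonding over one face of the iminium ion, and because C5 is trigonal no distinction between its CH2 neighbours is needed. The C6 stereocentre follows from C5, since an oxirane on a six-membered ring can only be cis-fused. The step needs chemoselectivity for C5=C6 over C12'=C13', which is secured because hydrogen peroxide attacks only the iminium-activated, electron-poor alkene and the aqueous medium disfavours peracid formation from trifluoroacetate. The β,β-disubstitution slows the addition, so a lipophilic co-solvent and gentle warming are used.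

Step 6
Reactants: 11 (1S,6S)-6-[(12Z)-16-phenylhexadec-12-en-1-yl]-7-oxabicyclo[4.1.0]heptan-2-one
Product: 12 trimethyl({(1S,6S)-6-[(12Z)-16-phenylhexadec-12-en-1-yl]-7-oxabicyclo[4.1.0]hept-2-en-2-yl}oxy)silane
Conditions: Me3SiCl, LiN(SiMe3)2, THF, −78 °C (in situ quench)
Reagents that add atoms: chlorotrimethylsilane, C[Si](C)(C)Cl
Why: Kinetic enolisation with O-silylation as the enolate forms; only the C2 protons can be removed, because an enolate toward C6 would need a double bond exocyclic to the oxirane, and the low temperature and immediate trapping keep the oxirane closed.

Step 7
Reactants: 12 trimethyl({(1S,6S)-6-[(12Z)-16-phenylhexadec-12-en-1-yl]-7-oxabicyclo[4.1.0]hept-2-en-2-yl}oxy)silane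
Product: 13 (1S,6S)-6-[(12Z)-16-phenylhexadec-12-en-1-yl]-7-oxabicyclo[4.1.0]hept-3-en-2-one
Conditions: Pd(OAc)2 (1.05 equiv), MeCN, rt
Reagents that add atoms: none
Why: Saegusa–Ito oxidation: the silyl enol ether is converted into a divalent palladium enolate, and β-hydride elimination from C3 gives the enone and zerovalent palladium; the position of the enol ether fixes the alkene at C2=C3, and the neutral, room-temperature conditions should spare the oxirane.

Step 8
Reactants: 13 (1S,6S)-6-[(12Z)-16-phenylhexadec-12-en-1-yl]-7-oxabicyclo[4.1.0]hept-3-en-2-one
Product: 14 (1R,2R,6S)-6-[(12Z)-16-phenylhexadec-12-en-1-yl]-7-oxabicyclo[4.1.0]hept-3-en-2-ol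
Conditions: NaBH4, CeCl3·7H2O, MeOH/THF, −78 °C
Reagents that add atoms: none
Why: Luche reduction: the cerium-activated methoxyborohydride adds to the carbonyl carbon only (1,2) and should approach on the face opposite the oxirane oxygen, which shields and electrostatically disfavours its own face; the new hydroxyl is then cis to the oxirane and so cis to the C5 oxygen. The low temperature limits base-induced opening of the oxirane.

Step 9
Reactants: 14 (1R,2R,6S)-6-[(12Z)-16-phenylhexadec-12-en-1-yl]-7-oxabicyclo[4.1.0]hept-3-en-2-ol
Product: 15 (1S,3S)-1-[(12Z)-16-phenylhexadec-12-en-1-yl]cyclohex-4-ene-1,3-diol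
Conditions: LiAlH4, THF, 0 °C to rt; H2O then aq. NaOH
Reagents that add atoms: none
Why: SN2 hydride opening of a trisubstituted oxirane at its secondary carbon C6, the fully substituted C5 being inaccessible; C6 becomes a CH2 group, the C5–O bond is never broken, and the cis relationship set in step 8 becomes the cis-1,3-diol. Isolated alkenes and the allylic alkoxide are inert to LiAlH4 under these conditions.

## Compound list

1 | (4-bromobutyl)benzene | BrCCCCc1ccccc1 | starting material
2 | (4-phenylbutyl)triphenylphosphonium bromide | [Br-].c1ccc(cc1)CCCC[P+](c1ccccc1)(c1ccccc1)c1ccccc1 | intermediate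
3 | 12-bromododecan-1-ol | OCCCCCCCCCCCCBr | starting material
4 | 12-bromododecanal | O=CCCCCCCCCCCCBr | intermediate
5 | (4-phenylbutylidene)triphenyl-λ5-phosphane (ylide) | c1ccc(cc1)CCCC=P(c1ccccc1)(c1ccccc1)c1ccccc1 | intermediate (not isolated)
6 | [(4Z)-16-bromohexadec-4-en-1-yl]benzene | BrCCCCCCCCCCC/C=C\CCCc1ccccc1 | intermediate
7 | 3-ethoxycyclohex-2-en-1-one | CCOC1=CC(=O)CCC1 | starting material
8 | bromo[(12Z)-16-phenylhexadec-12-en-1-yl]magnesium | Br[Mg]CCCCCCCCCCC/C=C\CCCc1ccccc1 | intermediate (not isolated)
9 | 3-ethoxy-1-[(12Z)-16-phenylhexadec-12-en-1-yl]cyclohex-2-en-1-ol (racemic; present as its bromomagnesium alkoxide) | CCOC1=CC(O)(CCCCCCCCCCC/C=C\CCCc2ccccc2)CCC1 | intermediate (not isolated)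
10 | 3-[(12Z)-16-phenylhexadec-12-en-1-yl]cyclohex-2-en-1-one | O=C1C=C(CCCCCCCCCCC/C=C\CCCc2ccccc2)CCC1 | intermediate
11 | (1S,6S)-6-[(12Z)-16-phenylhexadec-12-en-1-yl]-7-oxabicyclo[4.1.0]heptan-2-one | O=C1CCC[C@@](O2)(CCCCCCCCCCC/C=C\CCCc3ccccc3)[C@@H]12 | intermediate
12 | trimethyl({(1S,6S)-6-[(12Z)-16-phenylhexadec-12-en-1-yl]-7-oxabicyclo[4.1.0]hept-2-en-2-yl}oxy)silane | C[Si](C)(C)OC1=CCC[C@@](O2)(CCCCCCCCCCC/C=C\CCCc3ccccc3)[C@@H]12 | intermediate
13 | (1S,6S)-6-[(12Z)-16-phenylhexadec-12-en-1-yl]-7-oxabicyclo[4.1.0]hept-3-en-2-one | O=C1C=CC[C@@](O2)(CCCCCCCCCCC/C=C\CCCc3ccccc3)[C@@H]12 | intermediate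
14 | (1R,2R,6S)-6-[(12Z)-16-phenylhexadec-12-en-1-yl]-7-oxabicyclo[4.1.0]hept-3-en-2-ol | O[C@@H]1C=CC[C@@](O2)(CCCCCCCCCCC/C=C\CCCc3ccccc3)[C@@H]12 | intermediate
15 | (1S,3S)-1-[(12Z)-16-phenylhexadec-12-en-1-yl]cyclohex-4-ene-1,3-diol | O[C@@H]1C=CC[C@@](O)(CCCCCCCCCCC/C=C\CCCc2ccccc2)C1 | target

## Step count and least certain steps

Total step count: 9. Longest linear sequence: 8 steps (steps 2 to 9 from 3, or steps 1 and 3 to 9 from 1).

**Step 5 (key step).**
- What may go wrong: the conjugate addition to a β,β-disubstituted and very lipophilic enone may be slow, so conversion may stall. Facial discrimination may be incomplete. The sense of induction may be the reverse of the one assumed. Slow electrophilic oxidation of the chain alkene could set in if peracid builds up.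
- Fallback (from 10, back at 11): reagent-controlled reduction of 10 with (S)-2-methyl-CBS-oxazaborolidine and catecholborane in toluene at −78 °C. Catecholborane is chosen so that the chain alkene is not hydroborated, and this catalyst enantiomer is the one expected if the alkenyl side acts as the large group. This should give (1R)-3-[(12Z)-16-phenylhexadec-12-en-1-yl]cyclohex-2-en-1-ol F1. Hydroxyl-directed epoxidation with VO(acac)2 and tert-butyl hydroperoxide touches only the allylic alkene and adds oxygen syn to the hydroxyl, giving (1R,2R,6S)-6-[(12Z)-16-phenylhexadec-12-en-1-yl]-7-oxabicyclo[4.1.0]heptan-2-ol F2. Oxidation of F2 with Dess–Martin periodinane buffered by NaHCO3 returns to 11.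

**Step 7.**
- What may go wrong: a palladium hydride formed after β-hydride elimination may isomerise the chain Z-alkene. The silyl enol ether may hydrolyse back to 11. The product may aromatise by deprotonation at C4 and opening of the oxirane.
- Fallback (from 12, back at 13): metal-free dehydrogenation of 12 with the complex of IBX and 4-methoxypyridine N-oxide in DMSO at room temperature. This is a single-electron oxidation of the silyl enol ether in which no metal hydride can form. It gives 13 directly and makes no compound outside the list (F0).

**Step 8.**
- What may go wrong: facial selectivity may be poor because the C5 chain leans toward the face from which hydride must come. Conjugate reduction may compete. Methoxide may open the oxirane with aromatisation.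
- Fallback (from 13, back at 14): the reduction is accepted as it falls, and the C2 epimer, (1R,2S,6S)-6-[(12Z)-16-phenylhexadec-12-en-1-yl]-7-oxabicyclo[4.1.0]hept-3-en-2-ol F3, is separated. Mitsunobu inversion (4-nitrobenzoic acid, PPh3, diisopropyl azodicarboxylate, THF, 0 °C) gives (1R,2R,6S)-6-[(12Z)-16-phenylhexadec-12-en-1-yl]-7-oxabicyclo[4.1.0]hept-3-en-2-yl 4-nitrobenzoate F4. Methanolysis with K2CO3 in MeOH gives 14.

**Step 9.**
- What may go wrong: hydride attack at C6 may be slow, because C6 lies between the alkoxide-bearing C1 and the quaternary C5. Lewis-acid-assisted ionisation at C5 could then compete, with delivery of hydride to C5 or rearrangement and loss of the tertiary carbinol.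
- Fallback (from 13, back at 15, bypassing 14): the C6–O bond is cleaved at the ketone stage, where electron transfer to the carbonyl breaks only the α C–O bond. SmI2 in THF/MeOH at −90 °C should give (5S)-5-hydroxy-5-[(12Z)-16-phenylhexadec-12-en-1-yl]cyclohex-2-en-1-one F5, which is kept cold and neutral to avoid dehydration. C1 is then set by reagent control with (R)-2-methyl-CBS-oxazaborolidine and catecholborane in toluene at −78 °C, giving 15.

## Further compounds

F1 | step 5 | (1R)-3-[(12Z)-16-phenylhexadec-12-en-1-yl]cyclohex-2-en-1-ol | O[C@@H]1CCCC(CCCCCCCCCCC/C=C\CCCc2ccccc2)=C1
F2 | step 5 | (1R,2R,6S)-6-[(12Z)-16-phenylhexadec-12-en-1-yl]-7-oxabicyclo[4.1.0]heptan-2-ol | O[C@@H]1CCC[C@@](O2)(CCCCCCCCCCC/C=C\CCCc3ccccc3)[C@@H]12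
F0 | step 7 | none | none
F3 | step 8 | (1R,2S,6S)-6-[(12Z)-16-phenylhexadec-12-en-1-yl]-7-oxabicyclo[4.1.0]hept-3-en-2-ol | O[C@H]1C=CC[C@@](O2)(CCCCCCCCCCC/C=C\CCCc3ccccc3)[C@@H]12
F4 | step 8 | (1R,2R,6S)-6-[(12Z)-16-phenylhexadec-12-en-1-yl]-7-oxabicyclo[4.1.0]hept-3-en-2-yl 4-nitrobenzoate | O=C(O[C@@H]1C=CC[C@@](O2)(CCCCCCCCCCC/C=C\CCCc3ccccc3)[C@@H]12)c1ccc(cc1)[N+](=O)[O-]
F5 | step 9 | (5S)-5-hydroxy-5-[(12Z)-16-phenylhexadec-12-en-1-yl]cyclohex-2-en-1-one | O=C1C=CC[C@@](O)(CCCCCCCCCCC/C=C\CCCc2ccccc2)C1
A1 | alternative 1 | tert-butyl (1S)-1-[12-(tert-butyldimethylsilyloxy)dodecyl]cyclohex-3-en-1-yl carbonate | C1=CCC[C@@](OC(=O)OC(C)(C)C)(CCCCCCCCCCCCO[Si](C)(C)C(C)(C)C)C1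
A2 | alternative 1 | (1S,5S,6S)-6-iodo-1-[12-(tert-butyldimethylsilyloxy)dodecyl]-2,4-dioxabicyclo[3.3.1]nonan-3-one | O=C2O[C@@H]1[C@@H](I)CC[C@@](O2)(CCCCCCCCCCCCO[Si](C)(C)C(C)(C)C)C1
A3 | alternative 2 | (5S,6S)-5-(tert-butyldimethylsilyloxy)-6-ethenyl-3-[(4-methoxybenzyl)oxy]oxan-2-one (either C3 epimer) | C=C[C@@H]1OC(=O)C(OCc2ccc(OC)cc2)C[C@@H]1O[Si](C)(C)C(C)(C)C
A4 | alternative 2 | (1S,5S)-5-(tert-butyldimethylsilyloxy)-1-[(4-methoxybenzyl)oxy]cyclohex-3-ene-1-carboxylic acid | CC(C)(C)[Si](C)(C)O[C@@H]1C=CC[C@@](OCc2ccc(OC)cc2)(C(=O)O)C1
A5 | alternative 3 | [(2S)-2-[(12Z)-16-phenylhexadec-12-en-1-yl]oxiran-2-yl]methyl 4-methylbenzenesulfonate | Cc1ccc(cc1)S(=O)(=O)OC[C@]1(CCCCCCCCCCC/C=C\CCCc2ccccc2)CO1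
A6 | alternative 3 | (4S,16Z)-4-[(1,3-dithian-2-yl)methyl]-20-phenylicosa-1,16-dien-4-ol | C=CC[C@@](O)(CCCCCCCCCCC/C=C\CCCc1ccccc1)CC2SCCCS2
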